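The data come from a simulation from invented constants, noise included.

10.0 s was the number the meeting opened on, because the green run is already flat at that first reading.

| setting | green | grey | blue | spring | dawn | summer | winter |
|---|---|---|---|---|---|---|---|
| substrate | 0.50 mM | 0.50 mM | 0.50 mM | 0.50 mM (fed, over 1.5 min) | 0.50 mM | 0.50 mM | 0.50 mM |
| coupling partner | 1 equiv | 0.67 equiv | 1.5 equiv | 1.00 equiv | 1.00 equiv (fed, over 1.5 min) | 1.00 equiv (in portions, 4, over 1.5 min) | 1.00 equiv |
| remark | run made earlier | run made earlier | run made earlier | all else is in the flask from the start; the feed brings no volume worth counting | all else is in the flask from the start; the feed brings no volume worth counting | first portion at the start, last at 1.5 min | everything together at the start |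
| time |  |  |  | 2.5 min | 2.5 min | 2.5 min | 2.5 min |

| run | time / s | bis adduct / % | triple product / % |
|---|---|---|---|
| green | 10.0 | 9.8 | 14.5 |
| green | 15.0 | 12.0 | 11.7 |
| green | 40.0 | 9.9 | 14.5 |
| green | 90.0 | 9.7 | 13.2 |
| grey | 10.0 | 7.4 | 6.2 |
| grey | 15.0 | 6.6 | 6.5 |
| grey | 40.0 | 8.7 | 6.7 |
| grey | 90.0 | 7.7 | 6.7 |
| blue | 12.0 | 12.1 | 23.7 |
| blue | 30.0 | 11.3 | 22.5 |
| blue | 60.0 | 11.0 | 23.4 |
| blue | 90.0 | 11.2 | 24.7 |

(scatter of a reading: 1 percentage point)



* the flask that comes out highest in amount of bis adduct, in percent of the substrate charged; "all alike" if 1.5 percentage points covers them all (spring / dawn / summer / winter / all alike)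
* amount of bis adduct at the end, in percent of the substrate charged, spring
* amount of bis adduct at the end, in percent of the substrate charged, dawn
* amount of bis adduct at the end, in percent of the substrate charged, summer
* amount of bis adduct at the end, in percent of the substrate charged, winter

The chair asked what a run so flat means for flasks fed over 1.5 min. The first speaker proposed to keep the feed time over the time a batch needs to go flat, 9.00, as the slice number; it is a lower figure, she said, since the flattening may be quicker than the first reading shows. Because the feed lasts longer than the flattening, she argued, spring, where substrate is fed to the whole charge of coupling partner, reacts slice by slice, so the ratio [coupling partner]/[substrate] met within one slice counts there; for dawn and summer she claimed nothing of the kind.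

The second speaker read the runs. On mean readings, triple product per bis adduct climbs from 0.859 in grey through 1.30 in green to 2.07 in blue. He concluded that a high ratio carries material past bis adduct, while grey shows that a low ratio yields less of it.

The first speaker applied this to spring, whose opening slice meets 9.00 equiv, beyond blue. She then went round once more: the coupling partner taken up by the opening slices is subtracted from what the later slices of spring meet, so those slices meet a lower ratio, with coupling partner as the limiting reagent. The minutes record her reckoning: winter repeats the green recipe, near 10.3 %, and spring falls below it by more than 1.5 percentage points, with no figure put on it, while dawn and summer were left open.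

The forecast gave 10.1 %, 10.1 %, 10.1 % and 10.1 % for spring, dawn, summer and winter, hence all alike, holding that “addition order should not matter”.

The flasks give 1.30 % in spring, 0.633 % in dawn, 2.29 % in summer and 10.2 % in winter, so the highest is winter.

    substrate + coupling partner → first product (k = 2800 M⁻¹ s⁻¹)
    coupling partner + first product → bis adduct (k = 3200 M⁻¹ s⁻¹)
    coupling partner + bis adduct → triple product (k = 8700 M⁻¹ s⁻¹)
    2 substrate → self-condensation product (k = 140 M⁻¹ s⁻¹)
    coupling partner + triple product → over-reaction product (k = 1300 M⁻¹ s⁻¹)

In winter, the first coupling alone gives the coupling partner a half-life of 0.73 s at 0.00512 min. The feed time is 123 such half-lives, more than the slice number of 9.00. Spring's coupling partner stands at 0 % at 1.25 min, inside the feed, with bis adduct at 1.30 %, while dawn, at 0.633 %, ends with 70.8 % of self-condensation product against 38.0 % in winter.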